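**Retrosynthetic overview**

1. Feature: the inner dihydrobenzofuran (O1', C2' with 4-hydroxyphenyl and (S) configuration, C3', C4'–OH, C6'–C bond) is (S)-naringenin with flavanone C4 pushed out of the heterocycle; the outer one (O1, C2 (R), C3, C4–OH, styryl at C6) is the same unit in mirror-image form. The target is (2R,3R,2'S,3'S), both rings trans.
2. Disconnections, last to first: seven O–CH3 bonds (BBr3); C6–CH= (Heck reaction of the C6 triflate with 4-methoxystyrene); C3–C6' (decarboxylative arylation of the outer C3 acid with the inner C6' boronic acid); C3'–aryl (the same reaction with 3,5-dimethoxyphenylboronic acid).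
3. Both 3-carboxylic acids come from ring contraction of the two enantiomers of one protected flavanone: (S) from naringenin, (R) by racemisation and chiral chromatography.
4. Ring formation order: inner dihydrofuran (step 3), then outer dihydrofuran (step 10); all six benzene rings are bought in.

Key step: step 3

Remark on the chemistry: the hydrogen-bonded 5-OH of a flavanone reacts too slowly with diazoalkanes, so both free phenols are methylated with MeI/Ag2O, which likewise works without a soluble base.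
Remark: flavanone 4 from step 2 is divided between step 3 and step 9; steps 10 and 11 repeat steps 3 and 4 on the mirror-image series.

**Route**

Step 1
Reactants: 1 (S)-naringenin; 2 benzyl bromide
Product: 3 (2S)-7-(benzyloxy)-5-hydroxy-2-(4-hydroxyphenyl)chroman-4-one
Conditions: BnBr (1.05 equiv), KHCO3 (1.2 equiv), DMF, rt
Reagents that add atoms: benzyl bromide 2, BrCc1ccccc1
Why: Williamson etherification in which bicarbonate ionises only the 7-OH (para to the C4 carbonyl, the most acidic), while the 5-OH is held in its hydrogen bond to C4=O and the 4'-OH and C3–H stay un-ionised, so the other phenols and the C2 centre (which opens only through a 4'-phenoxide or a C3 enolate) should be left alone.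

Step 2
Reactants: 3 (2S)-7-(benzyloxy)-5-hydroxy-2-(4-hydroxyphenyl)chroman-4-one
Product: 4 (2S)-7-(benzyloxy)-5-methoxy-2-(4-methoxyphenyl)chroman-4-one
Conditions: MeI (10 equiv), Ag2O (3 equiv), DMF, rt, dark
Reagents that add atoms: iodomethane, CI
Why: Purdie–Kuhn methylation, in which silver oxide activates MeI and takes up HI without a soluble base, should methylate the ordinary 4'-OH and the hydrogen-bonded 5-OH while leaving C3–H and hence C2 (S) untouched; the enantiomeric purity of 4 is to be checked on the chiral phase of step 9, which can also upgrade it.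

Step 3
Reactants: 4 (2S)-7-(benzyloxy)-5-methoxy-2-(4-methoxyphenyl)chroman-4-one
Product: 7 methyl (2S,3S)-6-(benzyloxy)-4-methoxy-2-(4-methoxyphenyl)-2,3-dihydro-1-benzofuran-3-carboxylate, via 2H-chromene enol ether 5 (not isolated), via trans C3 iodane ketal 6 (not isolated)
Conditions: PhI(OAc)2 (1.3 equiv), conc. H2SO4 (0.3 equiv), HC(OMe)3, 0 °C to rt
Reagents that add atoms: trimethyl orthoformate, COC(OC)OC
Why: Acid and orthoformate turn the ketone into enol ether 5, whose C3 attacks the trivalent iodine of PhI(OAc)2 on the face away from the pseudo-equatorial C2 aryl group while methanol caps C4, giving iodane 6 with C3–I trans to the aryl group. In 6 the ring bond C4–C4a lies antiperiplanar to the equatorial C3–I bond, so C4a (activated by O1, 5-OMe and 7-OBn) shifts from C4 to C3 as iodobenzene leaves, and the dimethoxycarbenium ion left at the old C4 loses a methyl group to become the ester. The closest known reaction type is the oxidative ring contraction of flavanones with trivalent iodine reagents or thallium trinitrate in trimethyl orthoformate, a semipinacol-type 1,2-aryl shift. The dihydrofuran ring (O1', C2', C3', C3a', C7a') is thus closed by a 1,2-shift that forms C3'–C3a', not by an end-to-end cyclisation. C2' is not touched and keeps (S) from naringenin; C3' is set by inversion at the iodine-bearing carbon, which puts CO2Me trans to the aryl group, also the thermodynamic and epimerisable arrangement. The step needs ring-carbon migration to win over the 2-to-3 shift of the 4-methoxyphenyl group (isoflavone) and over dehydrogenation to the flavone, which the equatorial aryl group (its shift needs a diaxial arrangement) and the high migratory aptitude of the trioxygenated ring carbon secure; short, cold acid exposure limits racemisation through the chalcone.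

Step 4
Reactants: 7 methyl (2S,3S)-6-(benzyloxy)-4-methoxy-2-(4-methoxyphenyl)-2,3-dihydro-1-benzofuran-3-carboxylate
Product: 8 (2S,3S)-6-(benzyloxy)-4-methoxy-2-(4-methoxyphenyl)-2,3-dihydro-1-benzofuran-3-carboxylic acid
Conditions: Me3SnOH (4 equiv), ClCH2CH2Cl, 80 °C; 1 M HCl wash
Reagents that add atoms: trimethyltin hydroxide, C[Sn](C)(C)O
Why: Near-neutral acyl-oxygen ester hydrolysis with Me3SnOH avoids a C3 enolate, whose β-elimination of the O1 phenoxide would open the dihydrofuran irreversibly (re-closure would be 5-endo-trig).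

Step 5
Reactants: 8 (2S,3S)-6-(benzyloxy)-4-methoxy-2-(4-methoxyphenyl)-2,3-dihydro-1-benzofuran-3-carboxylic acid; 9 3,5-dimethoxyphenylboronic acid
Product: 11 (2S,3S)-6-(benzyloxy)-3-(3,5-dimethoxyphenyl)-4-methoxy-2-(4-methoxyphenyl)-2,3-dihydro-1-benzofuran, via tetrachlorophthalimidoyl ester 10 (not isolated)
Conditions: N-hydroxytetrachlorophthalimide (TCNHPI), N,N'-diisopropylcarbodiimide, DMAP (cat.), CH2Cl2, rt; solvent exchange; then 9 (3 equiv), NiCl2·6H2O (20 mol %), bathophenanthroline (22 mol %), Et3N (10 equiv), 1,4-dioxane/DMF 10:1, 75 °C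
Reagents that add atoms: 3,5-dimethoxyphenylboronic acid 9, COc1cc(OC)cc(B(O)O)c1
Why: Nickel-catalysed decarboxylative Suzuki-type arylation of a redox-active ester, in which an arylnickel species reduces 10 to the planar C3' benzylic radical (loss of CO2) and recaptures it on the face away from the C2' aryl group before reductive elimination, so the new C3' centre is set trans (3'S) by the fixed C2' centre.

Step 6
Reactants: 11 (2S,3S)-6-(benzyloxy)-3-(3,5-dimethoxyphenyl)-4-methoxy-2-(4-methoxyphenyl)-2,3-dihydro-1-benzofuran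
Product: 12 (2S,3S)-3-(3,5-dimethoxyphenyl)-4-methoxy-2-(4-methoxyphenyl)-2,3-dihydro-1-benzofuran-6-ol
Conditions: H2 (1 atm), Pd/C (10 wt %), EtOAc/MeOH, rt, stopped at full conversion
Reagents that add atoms: none
Why: Hydrogenolysis of the primary benzyl aryl ether is much faster than cleavage of the hindered secondary ring C2'–O1' bond, and no alkene is present yet.

Step 7
Reactants: 12 (2S,3S)-3-(3,5-dimethoxyphenyl)-4-methoxy-2-(4-methoxyphenyl)-2,3-dihydro-1-benzofuran-6-ol
Product: 13 (2S,3S)-3-(3,5-dimethoxyphenyl)-4-methoxy-2-(4-methoxyphenyl)-2,3-dihydro-1-benzofuran-6-yl trifluoromethanesulfonate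
Conditions: Tf2O (1.2 equiv), pyridine, CH2Cl2, 0 °C
Reagents that add atoms: trifluoromethanesulfonic anhydride, FC(F)(F)S(=O)(=O)OS(=O)(=O)C(F)(F)F
Why: O-Sulfonylation of the only free phenol turns the naringenin 7-oxygen into a leaving group for carbon–carbon bond formation at C6'.

Step 8
Reactants: 13 (2S,3S)-3-(3,5-dimethoxyphenyl)-4-methoxy-2-(4-methoxyphenyl)-2,3-dihydro-1-benzofuran-6-yl trifluoromethanesulfonate
Product: 14 [(2S,3S)-3-(3,5-dimethoxyphenyl)-4-methoxy-2-(4-methoxyphenyl)-2,3-dihydro-1-benzofuran-6-yl]boronic acid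
Conditions: B2(OH)4 (3 equiv), Pd(OAc)2 (2 mol %), XPhos (4 mol %), KOAc (3 equiv), EtOH, 80 °C
Reagents that add atoms: tetrahydroxydiboron, OB(O)B(O)O
Why: Miyaura-type borylation of an aryl triflate with tetrahydroxydiboron gives the free boronic acid directly at C6', a position flanked only by hydrogen atoms.

Step 9
Reactants: 4 (2S)-7-(benzyloxy)-5-methoxy-2-(4-methoxyphenyl)chroman-4-one
Product: 17 (2R)-7-(benzyloxy)-5-methoxy-2-(4-methoxyphenyl)chroman-4-one, via ring-opened chalcone 15 (not isolated), via racemic flavanone 16 (not isolated)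
Conditions: DBU (0.2 equiv), EtOH, 70 °C; AcOH; then preparative chiral SFC on amylose tris(3,5-dimethylphenylcarbamate), CO2/MeOH
Reagents that add atoms: none
Why: Reversible base-catalysed elimination to the 2'-hydroxychalcone and oxa-Michael re-closure scrambles C2, and flavanones separate on polysaccharide carbamate phases; the (R) peak is the one that does not co-elute with chiral-pool 4, and the (S) half returns to step 3.

Step 10
Reactants: 17 (2R)-7-(benzyloxy)-5-methoxy-2-(4-methoxyphenyl)chroman-4-one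
Product: 20 methyl (2R,3R)-6-(benzyloxy)-4-methoxy-2-(4-methoxyphenyl)-2,3-dihydro-1-benzofuran-3-carboxylate, via 2H-chromene enol ether 18 (not isolated), via trans C3 iodane ketal 19 (not isolated)
Conditions: PhI(OAc)2 (1.3 equiv), conc. H2SO4 (0.3 equiv), HC(OMe)3, 0 °C to rt
Reagents that add atoms: trimethyl orthoformate, COC(OC)OC
Why: The same trivalent-iodine ring contraction as in step 3 on the mirror-image flavanone carries C2 (R) over and places the ester trans by inversion at the iodine-bearing carbon.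

Step 11
Reactants: 20 methyl (2R,3R)-6-(benzyloxy)-4-methoxy-2-(4-methoxyphenyl)-2,3-dihydro-1-benzofuran-3-carboxylate
Product: 21 (2R,3R)-6-(benzyloxy)-4-methoxy-2-(4-methoxyphenyl)-2,3-dihydro-1-benzofuran-3-carboxylic acid
Conditions: Me3SnOH (4 equiv), ClCH2CH2Cl, 80 °C; 1 M HCl wash
Reagents that add atoms: trimethyltin hydroxide, C[Sn](C)(C)O
Why: Near-neutral ester hydrolysis as in step 4 keeps the base-sensitive dihydrofuran closed.

Step 12
Reactants: 21 (2R,3R)-6-(benzyloxy)-4-methoxy-2-(4-methoxyphenyl)-2,3-dihydro-1-benzofuran-3-carboxylic acid; 14 [(2S,3S)-3-(3,5-dimethoxyphenyl)-4-methoxy-2-(4-methoxyphenyl)-2,3-dihydro-1-benzofuran-6-yl]boronic acid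
Product: 23 (2R,3R)-6-(benzyloxy)-3-[(2S,3S)-3-(3,5-dimethoxyphenyl)-4-methoxy-2-(4-methoxyphenyl)-2,3-dihydro-1-benzofuran-6-yl]-4-methoxy-2-(4-methoxyphenyl)-2,3-dihydro-1-benzofuran, via tetrachlorophthalimidoyl ester 22 (not isolated)
Conditions: TCNHPI, N,N'-diisopropylcarbodiimide, DMAP (cat.), CH2Cl2, rt; solvent exchange; then 14 (2 equiv), NiCl2·6H2O (20 mol %), bathophenanthroline (22 mol %), Et3N (10 equiv), 1,4-dioxane/DMF 10:1, 75 °C
Reagents that add atoms: boronic acid 14, OB(O)c1cc(OC)c2c(c1)O[C@H](c1ccc(OC)cc1)[C@H]2c1cc(OC)cc(OC)c1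
Why: The decarboxylative Suzuki-type arylation rehearsed in step 5 joins the two halves, the planar C3 radical being captured by the bulky arylnickel species on the face away from the C2 aryl group, which sets C3 trans (3R) under control of C2 (R).

Step 13
Reactants: 23 (the C6 benzyl ether from step 12)
Product: 24 (2R,3R)-3-[(2S,3S)-3-(3,5-dimethoxyphenyl)-4-methoxy-2-(4-methoxyphenyl)-2,3-dihydro-1-benzofuran-6-yl]-4-methoxy-2-(4-methoxyphenyl)-2,3-dihydro-1-benzofuran-6-ol
Conditions: H2 (1 atm), Pd/C (10 wt %), EtOAc/MeOH, rt, stopped at full conversion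
Reagents that add atoms: none
Why: Benzyl ether hydrogenolysis as in step 6, done before the stilbene alkene is introduced.

Step 14
Reactants: 24 (the C6 phenol from step 13)
Product: 25 (2R,3R)-3-[(2S,3S)-3-(3,5-dimethoxyphenyl)-4-methoxy-2-(4-methoxyphenyl)-2,3-dihydro-1-benzofuran-6-yl]-4-methoxy-2-(4-methoxyphenyl)-2,3-dihydro-1-benzofuran-6-yl trifluoromethanesulfonate
Conditions: Tf2O (1.2 equiv), pyridine, CH2Cl2, 0 °C
Reagents that add atoms: trifluoromethanesulfonic anhydride, FC(F)(F)S(=O)(=O)OS(=O)(=O)C(F)(F)F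
Why: O-Sulfonylation of the single free phenol activates C6 of the outer ring for the Heck reaction.

Step 15
Reactants: 25 (the C6 triflate from step 14); 26 4-methoxystyrene
Product: 27 hepta-O-methyl ether of the target, (2R,3R)-3-[(2S,3S)-3-(3,5-dimethoxyphenyl)-4-methoxy-2-(4-methoxyphenyl)-2,3-dihydro-1-benzofuran-6-yl]-4-methoxy-2-(4-methoxyphenyl)-6-[(E)-2-(4-methoxyphenyl)ethenyl]-2,3-dihydro-1-benzofuran
Conditions: Pd(OAc)2 (5 mol %), P(o-tol)3 (12 mol %), LiCl (3 equiv), Et3N (3 equiv), DMF, 100 °C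
Reagents that add atoms: 4-methoxystyrene 26, C=Cc1ccc(OC)cc1
Why: Mizoroki–Heck reaction in which chloride steers the triflate-derived arylpalladium through the neutral pathway, so the aryl group adds to the terminal alkene carbon and syn β-hydride elimination gives the (E)-stilbene.

Step 16
Reactants: 27 hepta-O-methyl ether of the target
Product: 28 target, 4-[(E)-2-{(2R,3R)-3-[(2S,3S)-3-(3,5-dihydroxyphenyl)-4-hydroxy-2-(4-hydroxyphenyl)-2,3-dihydro-1-benzofuran-6-yl]-4-hydroxy-2-(4-hydroxyphenyl)-2,3-dihydro-1-benzofuran-6-yl}ethenyl]phenol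
Conditions: BBr3 (20 equiv), CH2Cl2, −78 °C to rt; MeOH then water
Reagents that add atoms: none
Why: Lewis-acid cleavage of all seven aryl methyl ethers; should a C2–O bond ionise reversibly, it can re-close only to the more stable trans ring dictated by the fixed C3 and C3' centres, and the C6 styryl group has no nucleophilic ring within reach for cyclisation.

**Compound list**

1 | (S)-naringenin, (2S)-5,7-dihydroxy-2-(4-hydroxyphenyl)chroman-4-one | Oc1cc(O)c2c(c1)O[C@H](c1ccc(O)cc1)CC2=O | starting material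
2 | benzyl bromide | BrCc1ccccc1 | starting material
3 | (2S)-7-(benzyloxy)-5-hydroxy-2-(4-hydroxyphenyl)chroman-4-one | C(c1ccccc1)Oc1cc(O)c2c(c1)O[C@H](c1ccc(O)cc1)CC2=O | intermediate
4 | (2S)-7-(benzyloxy)-5-methoxy-2-(4-methoxyphenyl)chroman-4-one | C(c1ccccc1)Oc1cc(OC)c2c(c1)O[C@H](c1ccc(OC)cc1)CC2=O | intermediate
5 | (2S)-7-(benzyloxy)-4,5-dimethoxy-2-(4-methoxyphenyl)-2H-chromene | C(c1ccccc1)Oc1cc(OC)c2c(c1)O[C@H](c1ccc(OC)cc1)C=C2OC | intermediate
6 | 2,3-trans 3-[acetoxy(phenyl)-λ3-iodanyl]-7-(benzyloxy)-4,4,5-trimethoxy-2-(4-methoxyphenyl)chromane (C2 as in 4) | C(c1ccccc1)Oc1cc(OC)c2c(c1)O[C@H](c1ccc(OC)cc1)[C@@H](I(OC(C)=O)c1ccccc1)C2(OC)OC | intermediate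
7 | methyl (2S,3S)-6-(benzyloxy)-4-methoxy-2-(4-methoxyphenyl)-2,3-dihydro-1-benzofuran-3-carboxylate | C(c1ccccc1)Oc1cc(OC)c2c(c1)O[C@H](c1ccc(OC)cc1)[C@H]2C(=O)OC | intermediate
8 | (2S,3S)-6-(benzyloxy)-4-methoxy-2-(4-methoxyphenyl)-2,3-dihydro-1-benzofuran-3-carboxylic acid | C(c1ccccc1)Oc1cc(OC)c2c(c1)O[C@H](c1ccc(OC)cc1)[C@H]2C(=O)O | intermediate
9 | 3,5-dimethoxyphenylboronic acid | COc1cc(OC)cc(B(O)O)c1 | starting material
10 | 4,5,6,7-tetrachloro-1,3-dioxoisoindolin-2-yl ester of acid 8 | C(c1ccccc1)Oc1cc(OC)c2c(c1)O[C@H](c1ccc(OC)cc1)[C@H]2C(=O)ON1C(=O)c2c(Cl)c(Cl)c(Cl)c(Cl)c2C1=O | intermediate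
11 | (2S,3S)-6-(benzyloxy)-3-(3,5-dimethoxyphenyl)-4-methoxy-2-(4-methoxyphenyl)-2,3-dihydro-1-benzofuran | C(c1ccccc1)Oc1cc(OC)c2c(c1)O[C@H](c1ccc(OC)cc1)[C@H]2c1cc(OC)cc(OC)c1 | intermediate
12 | (2S,3S)-3-(3,5-dimethoxyphenyl)-4-methoxy-2-(4-methoxyphenyl)-2,3-dihydro-1-benzofuran-6-ol | Oc1cc(OC)c2c(c1)O[C@H](c1ccc(OC)cc1)[C@H]2c1cc(OC)cc(OC)c1 | intermediate
13 | (2S,3S)-3-(3,5-dimethoxyphenyl)-4-methoxy-2-(4-methoxyphenyl)-2,3-dihydro-1-benzofuran-6-yl trifluoromethanesulfonate | FC(F)(F)S(=O)(=O)Oc1cc(OC)c2c(c1)O[C@H](c1ccc(OC)cc1)[C@H]2c1cc(OC)cc(OC)c1 | intermediate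
14 | [(2S,3S)-3-(3,5-dimethoxyphenyl)-4-methoxy-2-(4-methoxyphenyl)-2,3-dihydro-1-benzofuran-6-yl]boronic acid | OB(O)c1cc(OC)c2c(c1)O[C@H](c1ccc(OC)cc1)[C@H]2c1cc(OC)cc(OC)c1 | intermediate
15 | (E)-1-[4-(benzyloxy)-2-hydroxy-6-methoxyphenyl]-3-(4-methoxyphenyl)prop-2-en-1-one | C(c1ccccc1)Oc1cc(OC)c(C(=O)/C=C/c2ccc(OC)cc2)c(O)c1 | intermediate
16 | racemic 7-(benzyloxy)-5-methoxy-2-(4-methoxyphenyl)chroman-4-one | C(c1ccccc1)Oc1cc(OC)c2c(c1)OC(c1ccc(OC)cc1)CC2=O | intermediate
17 | (2R)-7-(benzyloxy)-5-methoxy-2-(4-methoxyphenyl)chroman-4-one | C(c1ccccc1)Oc1cc(OC)c2c(c1)O[C@@H](c1ccc(OC)cc1)CC2=O | intermediate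
18 | (2R)-7-(benzyloxy)-4,5-dimethoxy-2-(4-methoxyphenyl)-2H-chromene | C(c1ccccc1)Oc1cc(OC)c2c(c1)O[C@@H](c1ccc(OC)cc1)C=C2OC | intermediate
19 | mirror image of iodane 6 (2,3-trans, C2 as in 17) | C(c1ccccc1)Oc1cc(OC)c2c(c1)O[C@@H](c1ccc(OC)cc1)[C@H](I(OC(C)=O)c1ccccc1)C2(OC)OC | intermediate
20 | methyl (2R,3R)-6-(benzyloxy)-4-methoxy-2-(4-methoxyphenyl)-2,3-dihydro-1-benzofuran-3-carboxylate | C(c1ccccc1)Oc1cc(OC)c2c(c1)O[C@@H](c1ccc(OC)cc1)[C@@H]2C(=O)OC | intermediate
21 | (2R,3R)-6-(benzyloxy)-4-methoxy-2-(4-methoxyphenyl)-2,3-dihydro-1-benzofuran-3-carboxylic acid | C(c1ccccc1)Oc1cc(OC)c2c(c1)O[C@@H](c1ccc(OC)cc1)[C@@H]2C(=O)O | intermediate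
22 | 4,5,6,7-tetrachloro-1,3-dioxoisoindolin-2-yl ester of acid 21 | C(c1ccccc1)Oc1cc(OC)c2c(c1)O[C@@H](c1ccc(OC)cc1)[C@@H]2C(=O)ON1C(=O)c2c(Cl)c(Cl)c(Cl)c(Cl)c2C1=O | intermediate
23 | (2R,3R)-6-(benzyloxy)-3-[(2S,3S)-3-(3,5-dimethoxyphenyl)-4-methoxy-2-(4-methoxyphenyl)-2,3-dihydro-1-benzofuran-6-yl]-4-methoxy-2-(4-methoxyphenyl)-2,3-dihydro-1-benzofuran | C(c1ccccc1)Oc1cc(OC)c2c(c1)O[C@@H](c1ccc(OC)cc1)[C@@H]2c1cc(OC)c2c(c1)O[C@H](c1ccc(OC)cc1)[C@H]2c1cc(OC)cc(OC)c1 | intermediate
24 | C6 phenol of 23 (benzyl removed) | Oc1cc(OC)c2c(c1)O[C@@H](c1ccc(OC)cc1)[C@@H]2c1cc(OC)c2c(c1)O[C@H](c1ccc(OC)cc1)[C@H]2c1cc(OC)cc(OC)c1 | intermediate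
25 | C6 trifluoromethanesulfonate of 24 | FC(F)(F)S(=O)(=O)Oc1cc(OC)c2c(c1)O[C@@H](c1ccc(OC)cc1)[C@@H]2c1cc(OC)c2c(c1)O[C@H](c1ccc(OC)cc1)[C@H]2c1cc(OC)cc(OC)c1 | intermediate
26 | 4-methoxystyrene | C=Cc1ccc(OC)cc1 | starting material
27 | hepta-O-methyl ether of the target, (2R,3R,2'S,3'S), (E)-stilbene | COc1ccc(/C=C/c2cc(OC)c3c(c2)O[C@@H](c2ccc(OC)cc2)[C@@H]3c2cc(OC)c3c(c2)O[C@H](c2ccc(OC)cc2)[C@H]3c2cc(OC)cc(OC)c2)cc1 | intermediate
28 | CNP0248228.3, (2R,3R,2'S,3'S) | Oc1ccc(/C=C/c2cc(O)c3c(c2)O[C@@H](c2ccc(O)cc2)[C@@H]3c2cc(O)c3c(c2)O[C@H](c2ccc(O)cc2)[C@H]3c2cc(O)cc(O)c2)cc1 | target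

**Step count**

Total: 16 steps. Longest linear sequence: 13 steps (1–8, then 12–16, from (S)-naringenin).

**Steps most likely to fail**

Step 3 (and its mirror, step 10). Several processes can divert the reaction:
- ketal formation may be slow, because the carbonyl is deactivated by the two para/ortho alkoxy groups;
- once the ketal has removed the deactivating carbonyl, the trialkoxy ring A may be attacked by the iodine reagent at C6 or C8;
- the 4-methoxyphenyl group may shift instead of the ring carbon, or the flavanone may simply be dehydrogenated;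
- the acid may erode C2 through the chalcone.

The fallback is a photochemical Wolff ring contraction, which makes the same skeletal change without oxidant or acid. It sets out from 4. Kinetic enolisation (LiHMDS, THF, −78 °C) and acylation with CF3CO2CH2CF3 should give the (2S)-3-(trifluoroacetyl)flavanone F1. Detrifluoroacetylative diazo transfer (MsN3, Et3N, MeCN, rt) should give the (2R)-3-diazoflavanone F2. Irradiation at 365 nm in MeOH moves the ring A carbon from the carbonyl carbon to the carbene carbon, and methanol traps the ketene as a cis/trans mixture of esters. Brief NaOMe (cat.) in MeOH at 0 °C equilibrates C3 to the trans ester 7, where the route is rejoined at step 4. The same sequence on 17 would give 20.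

Step 12 (step 5 is its rehearsal on a simple boronic acid). Transmetalation from the large boronic acid 14 may be slow. The benzylic C3 radical could then dimerise or abstract hydrogen, β-hydride loss from the alkylnickel would aromatise the ring to a benzofuran, and 14 may protodeboronate.

The fallback generates the radical by oxidation of the carboxylate and brings in the aryl partner by oxidative addition, so no boron-to-nickel transfer is needed. It sets out from triflate 13 and acid 21. Palladium-catalysed triflate-to-bromide exchange on 13 (Pd2(dba)3, t-BuBrettPhos, KBr, KF, 1,4-dioxane, 110 °C) should give the C6' aryl bromide F3. Dual photoredox/nickel decarboxylative arylation of 21 with F3 (Ir[dF(CF3)ppy]2(dtbbpy)PF6, NiCl2(dme), 4,4'-di-tert-butyl-2,2'-bipyridine, Cs2CO3, DMF, blue LEDs, rt) should then give 23 with the same trans preference, at close to 1:1 stoichiometry. The route is rejoined at step 13.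

Step 2. The hydrogen-bonded 5-OH may be methylated only partly, and some C2 configuration may be lost by ring opening on the basic silver oxide surface.

The fallback gives up retention at this stage and takes the configuration from the resolution already in the route. It sets out from 3. MeI and K2CO3 in refluxing acetone open the ring and methylate, giving chalcone 15 (its chelated 2'-OH stays free). NaOAc in refluxing EtOH closes it to racemic flavanone 16. The chiral SFC of step 9 then delivers 4 and 17 in one run, in the 1:1 ratio the target needs, and the racemisation part of step 9 is no longer required. No compound outside the list arises (F0).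

**Further compounds**

F1 | step 3 | (2S)-7-(benzyloxy)-5-methoxy-2-(4-methoxyphenyl)-3-(trifluoroacetyl)chroman-4-one (C3 unassigned) | C(c1ccccc1)Oc1cc(OC)c2c(c1)O[C@H](c1ccc(OC)cc1)C(C(=O)C(F)(F)F)C2=O
F2 | step 3 | (2R)-7-(benzyloxy)-3-diazo-5-methoxy-2-(4-methoxyphenyl)chroman-4-one | C(c1ccccc1)Oc1cc(OC)c2c(c1)O[C@H](c1ccc(OC)cc1)C(=[N+]=[N-])C2=O
F3 | step 12 | (2S,3S)-6-bromo-3-(3,5-dimethoxyphenyl)-4-methoxy-2-(4-methoxyphenyl)-2,3-dihydro-1-benzofuran | Brc1cc(OC)c2c(c1)O[C@H](c1ccc(OC)cc1)[C@H]2c1cc(OC)cc(OC)c1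
F0 | step 2 | none | none
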